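The whole route depends on treating three phenolic oxygens as former formyl carbons. In the tetramer (rings A to D, counted from the 2,4,6-trihydroxyphenoxy end), the hydroxyl on C5 of ring B is para to ether carbon C2. The hydroxyls on C3 and C5 of ring C flank ether carbon C4. One peracid oxidation with in-flask methanolysis should therefore turn a heptamethylated trialdehyde into the corresponding triol, creating all three C–O bonds at once. The precursor is the complete four-ring ether chain carrying CHO at those three positions. Earlier in the route, the same formyl groups enable fluoride displacement at C4 of ring C and site-selective unmasking of the C2 oxygen of ring B.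

Key step: step 7

Remark on numbering: in ring B, C1 carries the oxygen to ring A, C2 the oxygen to ring C, and C3 and C5 the remaining oxygens. In ring C, C1 carries the oxygen to ring B, C4 the oxygen to ring D, and C3 and C5 the remaining oxygens. The target is achiral and no stereocentre arises anywhere.

Assumption: the four aromatic building blocks are taken to be catalogue compounds. The methyl group on the C2 oxygen of ring B serves as the temporary protecting group, so no separate protection step and no hydrogenolysis next to an aldehyde are needed.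

Step 1
Reactants: 1 3-iodo-4,5-dimethoxybenzaldehyde; 2 2,4,6-trimethoxyphenol
Product: 3 3,4-dimethoxy-5-(2,4,6-trimethoxyphenoxy)benzaldehyde
Conditions: CuI (10 mol %), picolinic acid (20 mol %), K3PO4, DMSO, 90 °C, argon
Reagents that add atoms: none
Why: Ullmann-type C–O coupling, in which the CuI/picolinic acid system is suited to di-ortho-substituted phenols and ortho-substituted aryl iodides, the non-enolisable aldehyde is inert to phosphate base, and exclusion of air protects the oxidisable phenol 2.

Step 2
Reactants: 3 3,4-dimethoxy-5-(2,4,6-trimethoxyphenoxy)benzaldehyde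
Product: 4 4-hydroxy-3-methoxy-5-(2,4,6-trimethoxyphenoxy)benzaldehyde
Conditions: LiCl, DMF, reflux; aq. HCl work-up
Reagents that add atoms: none
Why: Nucleophilic (SN2) O-demethylation by chloride, selective because only the methoxy group on C2 of ring B releases a phenoxide stabilised by a para formyl group and is twisted out of conjugation by two oxygen neighbours (as in the known conversion of 3,4,5-trimethoxybenzaldehyde into syringaldehyde), so the four unactivated methyl ethers should stay.

Step 3
Reactants: 5 5-bromo-2-fluoro-1,3-dimethylbenzene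
Product: 6 5-bromo-1,3-bis(dibromomethyl)-2-fluorobenzene
Conditions: NBS (excess), AIBN (cat.), PhCF3, reflux, visible light
Reagents that add atoms: N-bromosuccinimide, O=C1CCC(=O)N1Br
Why: Wohl–Ziegler benzylic bromination, in which the halogen-deactivated ring resists electrophilic bromination and each methyl group should stop at the gem-dibromide because a third hydrogen abstraction is sterically and electronically disfavoured.

Step 4
Reactants: 6 5-bromo-1,3-bis(dibromomethyl)-2-fluorobenzene
Product: 7 5-bromo-2-fluorobenzene-1,3-dicarbaldehyde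
Conditions: AgNO3, acetone–H2O, 60 °C, dark
Reagents that add atoms: water, O
Why: Silver-assisted hydrolysis of benzylic gem-dibromides to aldehydes, run under neutral to acidic conditions where no nucleophile strong enough to displace the newly activated fluoride is present.

Step 5
Reactants: 7 5-bromo-2-fluorobenzene-1,3-dicarbaldehyde; 8 3,4,5-trimethoxyphenol
Product: 9 5-bromo-2-(3,4,5-trimethoxyphenoxy)benzene-1,3-dicarbaldehyde
Conditions: K2CO3, DMF, rt to 60 °C
Reagents that add atoms: none
Why: Nucleophilic aromatic substitution by addition–elimination, in which two ortho formyl groups stabilise the Meisenheimer adduct at C4 of ring C, fluoride is the best leaving group for this mechanism, and the bromide meta to both formyl groups is not activated.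

Step 6
Reactants: 4 4-hydroxy-3-methoxy-5-(2,4,6-trimethoxyphenoxy)benzaldehyde; 9 5-bromo-2-(3,4,5-trimethoxyphenoxy)benzene-1,3-dicarbaldehyde
Product: 10 5-[4-formyl-2-methoxy-6-(2,4,6-trimethoxyphenoxy)phenoxy]-2-(3,4,5-trimethoxyphenoxy)benzene-1,3-dicarbaldehyde (the trialdehyde)
Conditions: CuI (20 mol %), N,N-dimethylglycine (40 mol %), Cs2CO3, 1,4-dioxane, 100 °C, argon
Reagents that add atoms: none
Why: Ullmann-type C–O coupling, in which the unhindered, electron-poor bromide on ring C compensates for the hindered, weakly nucleophilic phenoxide of 4, while aryloxy exchange at the activated C4 of ring C is uphill because it would trade the better-stabilised phenoxide of 4 for the more basic 3,4,5-trimethoxyphenoxide.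

Step 7
Reactants: 10 the trialdehyde
Product: 12 5-[4-hydroxy-2-methoxy-6-(2,4,6-trimethoxyphenoxy)phenoxy]-2-(3,4,5-trimethoxyphenoxy)benzene-1,3-diol (heptamethyl ether triol), via triformate 11 (not isolated)
Conditions: mCPBA (slight excess per CHO), Na2HPO4, CH2Cl2, 0 °C to rt; Me2S; then K2CO3, MeOH, rt, argon
Reagents that add atoms: mCPBA, O=C(OO)c1cccc(Cl)c1
Why: Each formyl carbon takes up the peracid to give a Criegee adduct whose aryl group shifts from carbon to the neighbouring peroxide oxygen as 3-chlorobenzoate departs, giving the three aryl formates of 11, and carbonate-promoted methanolysis then releases the phenols on C5 of ring B and on C3 and C5 of ring C. The closest known reaction type is the Baeyer–Villiger (Dakin-type) oxidation of 2- and 4-alkoxy- or aryloxybenzaldehydes, commonly paired with a preceding fluoride displacement on a fluorobenzaldehyde, and here it simply runs three times on one molecule. No ring is closed and no stereocentre is formed. The selectivity needed is aryl over hydride migration at every site, and it is secured because the migrating carbon is para to the C2 ether oxygen in ring B and ortho to the C4 ether oxygen in ring C, which stabilise the positive charge building up on the migrating ring. Rings A and D are protected from hydroxylation by the low temperature, the small excess of oxidant and the phosphate buffer, which also suppresses acid-induced Friedel–Crafts closure of ring D onto a neighbouring formyl group. Me2S destroys the remaining peracid before base exposes the oxidisable phenolates.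

Step 8
Reactants: 12 heptamethyl ether triol
Product: 13 5-[2,4-dihydroxy-6-(2,4,6-trihydroxyphenoxy)phenoxy]-2-(3,4,5-trihydroxyphenoxy)benzene-1,3-diol (CNP0018314.0)
Conditions: BBr3 (excess), CH2Cl2, −78 °C to rt, argon; ice-water quench
Reagents that add atoms: none
Why: Lewis-acid ether cleavage with BBr3, in which bromide attacks each boron-activated O–CH3 group while the diaryl ether bonds offer no sp3 carbon and stay intact, and an aqueous rather than methanolic quench avoids acid-catalysed re-etherification of the phloroglucinol-type rings.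

Compound list
1 | 3-iodo-4,5-dimethoxybenzaldehyde | COc1cc(C=O)cc(I)c1OC | starting material
2 | 2,4,6-trimethoxyphenol | COc1cc(OC)c(O)c(OC)c1 | starting material
3 | 3,4-dimethoxy-5-(2,4,6-trimethoxyphenoxy)benzaldehyde | COc1cc(OC)cc(OC)c1Oc1cc(C=O)cc(OC)c1OC | intermediate
4 | 4-hydroxy-3-methoxy-5-(2,4,6-trimethoxyphenoxy)benzaldehyde | COc1cc(OC)cc(OC)c1Oc1cc(C=O)cc(OC)c1O | intermediate
5 | 5-bromo-2-fluoro-1,3-dimethylbenzene | Cc1cc(Br)cc(C)c1F | starting material
6 | 5-bromo-1,3-bis(dibromomethyl)-2-fluorobenzene | Fc1c(C(Br)Br)cc(Br)cc1C(Br)Br | intermediate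
7 | 5-bromo-2-fluorobenzene-1,3-dicarbaldehyde | O=Cc1cc(Br)cc(C=O)c1F | intermediate
8 | 3,4,5-trimethoxyphenol | COc1cc(O)cc(OC)c1OC | starting material
9 | 5-bromo-2-(3,4,5-trimethoxyphenoxy)benzene-1,3-dicarbaldehyde | COc1cc(Oc2c(C=O)cc(Br)cc2C=O)cc(OC)c1OC | intermediate
10 | 5-[4-formyl-2-methoxy-6-(2,4,6-trimethoxyphenoxy)phenoxy]-2-(3,4,5-trimethoxyphenoxy)benzene-1,3-dicarbaldehyde | COc1cc(OC)cc(OC)c1Oc1cc(C=O)cc(OC)c1Oc1cc(C=O)c(Oc2cc(OC)c(OC)c(OC)c2)c(C=O)c1 | intermediate
11 | 5-[4-(formyloxy)-2-methoxy-6-(2,4,6-trimethoxyphenoxy)phenoxy]-2-(3,4,5-trimethoxyphenoxy)benzene-1,3-diyl diformate | COc1cc(OC)cc(OC)c1Oc1cc(OC=O)cc(OC)c1Oc1cc(OC=O)c(Oc2cc(OC)c(OC)c(OC)c2)c(OC=O)c1 | intermediate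
12 | 5-[4-hydroxy-2-methoxy-6-(2,4,6-trimethoxyphenoxy)phenoxy]-2-(3,4,5-trimethoxyphenoxy)benzene-1,3-diol | COc1cc(OC)cc(OC)c1Oc1cc(O)cc(OC)c1Oc1cc(O)c(Oc2cc(OC)c(OC)c(OC)c2)c(O)c1 | intermediate
13 | 5-[2,4-dihydroxy-6-(2,4,6-trihydroxyphenoxy)phenoxy]-2-(3,4,5-trihydroxyphenoxy)benzene-1,3-diol | Oc1cc(O)c(Oc2cc(O)cc(O)c2Oc2cc(O)c(Oc3cc(O)c(O)c(O)c3)c(O)c2)c(O)c1 | target

Total step count: 8
Longest linear sequence: 6 (steps 3, 4, 5, 6, 7, 8)

Steps most likely to fail

**Step 7.**
- **What may go wrong:** Each ring C formyl group feels a second carbonyl group and only a twisted aryloxy donor. Hydride shift may therefore compete with aryl shift and drain material towards carboxylic acids. The prolonged contact with peracid that three successive oxidations need may also start hydroxylation of rings A and D.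
- **Fallback:** The oxygens on C3 and C5 of ring C are bought instead of made, so only the well-behaved ring B aldehyde has to be oxidised. The fallback sets out from 4.
  - Catalogue 4-bromo-2,6-dimethoxyphenol is coupled with catalogue 5-iodo-1,2,3-trimethoxybenzene (CuI, picolinic acid, K3PO4, DMSO, 90 °C) to give 5-bromo-1,3-dimethoxy-2-(3,4,5-trimethoxyphenoxy)benzene F1.
  - Bromine–lithium exchange (n-BuLi, THF, −78 °C), B(OiPr)3 and mild acid hydrolysis give [3,5-dimethoxy-4-(3,4,5-trimethoxyphenoxy)phenyl]boronic acid F2.
  - Chan–Lam coupling of this electron-rich boronic acid with 4 (Cu(OAc)2, pyridine, 4 Å sieves, CH2Cl2, air, rt) gives the monoaldehyde F3.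
  - A single Baeyer–Villiger oxidation with buffered mCPBA passes through the aryl formate F4, and methanolysis gives the nonamethyl ether phenol F5.
  - BBr3 then cleaves nine methyl ethers, and the sequence comes back to the route at 13.

**Step 6.**
- **What may go wrong:** C–O bond formation may be slow because the phenoxide of 4 is flanked on both sides and weakened by its para formyl group. At the temperature needed, protodebromination of 9 and base-induced scrambling of aryloxy groups could then take over.
- **Fallback:** An oxidative coupling at room temperature in which ring C is the boron partner. The fallback sets out from 9.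
  - Miyaura borylation (B2pin2, Pd(dppf)Cl2, KOAc, dioxane, 80 °C) gives the pinacol boronate F6.
  - NaIO4 and NH4OAc in aqueous acetone free [3,5-diformyl-4-(3,4,5-trimethoxyphenoxy)phenyl]boronic acid F7.
  - Chan–Lam coupling of F7 with 4 (Cu(OAc)2, pyridine, Et3N, 4 Å sieves, CH2Cl2, air, rt) comes back to the route at 10. This coupling is known to accept acidic phenols with two ortho substituents.

**Step 8.**
- **What may go wrong:** Seven ether cleavages may not all go to completion. Partly methylated material would then travel with a very polar product, and the decaphenol may darken by air oxidation during aqueous isolation and chromatography.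
- **Fallback:** The product is isolated through a stable derivative. The fallback sets out from 12.
  - The crude material from the BBr3 reaction is not purified but peracetylated (Ac2O, pyridine, rt) to the decaacetate F8. This derivative is air-stable, can be chromatographed and can be separated from under-cleaved material.
  - Transesterification (catalytic NaOMe, MeOH, 0 °C, argon, then acidic ion-exchange resin and filtration) comes back to the route at 13.

Further compounds
F1 | step 7 | 5-bromo-1,3-dimethoxy-2-(3,4,5-trimethoxyphenoxy)benzene | COc1cc(Oc2c(OC)cc(Br)cc2OC)cc(OC)c1OC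
F2 | step 7 | [3,5-dimethoxy-4-(3,4,5-trimethoxyphenoxy)phenyl]boronic acid | COc1cc(Oc2c(OC)cc(B(O)O)cc2OC)cc(OC)c1OC
F3 | step 7 | 4-[3,5-dimethoxy-4-(3,4,5-trimethoxyphenoxy)phenoxy]-3-methoxy-5-(2,4,6-trimethoxyphenoxy)benzaldehyde | COc1cc(OC)cc(OC)c1Oc1cc(C=O)cc(OC)c1Oc1cc(OC)c(Oc2cc(OC)c(OC)c(OC)c2)c(OC)c1
F4 | step 7 | 4-[3,5-dimethoxy-4-(3,4,5-trimethoxyphenoxy)phenoxy]-3-methoxy-5-(2,4,6-trimethoxyphenoxy)phenyl formate | COc1cc(OC)cc(OC)c1Oc1cc(OC=O)cc(OC)c1Oc1cc(OC)c(Oc2cc(OC)c(OC)c(OC)c2)c(OC)c1
F5 | step 7 | 4-[3,5-dimethoxy-4-(3,4,5-trimethoxyphenoxy)phenoxy]-3-methoxy-5-(2,4,6-trimethoxyphenoxy)phenol | COc1cc(OC)cc(OC)c1Oc1cc(O)cc(OC)c1Oc1cc(OC)c(Oc2cc(OC)c(OC)c(OC)c2)c(OC)c1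
F6 | step 6 | 5-(4,4,5,5-tetramethyl-1,3,2-dioxaborolan-2-yl)-2-(3,4,5-trimethoxyphenoxy)benzene-1,3-dicarbaldehyde | COc1cc(Oc2c(C=O)cc(B3OC(C)(C)C(C)(C)O3)cc2C=O)cc(OC)c1OC
F7 | step 6 | [3,5-diformyl-4-(3,4,5-trimethoxyphenoxy)phenyl]boronic acid | COc1cc(Oc2c(C=O)cc(B(O)O)cc2C=O)cc(OC)c1OC
F8 | step 8 | decaacetate of 13 | CC(=O)Oc1cc(OC(C)=O)c(Oc2cc(OC(C)=O)cc(OC(C)=O)c2Oc2cc(OC(C)=O)c(Oc3cc(OC(C)=O)c(OC(C)=O)c(OC(C)=O)c3)c(OC(C)=O)c2)c(OC(C)=O)c1
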